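**Retrosynthetic overview**

1. Target 28 ⇐ acetylation of the primary OH (15) ⇐ acetonide cleavage (14) ⇐ esterification of keto acid 24 with (S)-solketal 25 (13); 24 ⇐ oxidation of the silyl ether (12) and Wacker oxidation of the butenyl group of 22 (11).
2. 22 ⇐ one operation (10) from the seven-membered 2-diazo ketone 13, alkyllithium 20 and MeI: photo-Wolff ring contraction to ketene 19, RLi addition, C-methylation of enolate 21. This forms the cyclohexane, the ketone C–C bond and the quaternary stereocentre.
3. 13 ⇐ regiospecific diazo transfer (5) ⇐ Cu-catalysed asymmetric conjugate addition with enolate silylation on 4,4-dimethylcyclohept-2-enone 6 (4) ⇐ cycloheptane-1,3-dione 1 (1–3). Iodide 18 ⇐ methyl hydrogen (R)-3-methylglutarate 14 (6–9).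
4. Enabling feature: cyclohexane C-1 is quaternary and carries a methyl group and the exocyclic ketone carbon (C-6 of the hexanoate). A cycloheptanone whose carbonyl carbon is extruded by Wolff shift leaves exactly such a carbon as a ketene. The ketene takes the side chain at C=O and the methyl at the ring carbon, anti to the C-2 substituent (acyl cis to the 3-oxobutyl chain, as required).
5. Ring order: the only carbocycle is carried as a seven-membered ring (steps 1–5) and becomes six-membered in step 10; the dioxolane of 25 is a protecting group only.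

Key step: step 10

Assumption: the Cu(OTf)2/phosphoramidite catalyst is taken to deliver the alkyl group to 4,4-dimethylcyclohept-2-en-1-one with the facial sense known for cyclohex-2-enone and cyclohept-2-enone, and the (S,R,R) ligand is specified on that basis.

**Route**

Step 1
Reactants: 1 cycloheptane-1,3-dione
Product: 2 3-(2-methylpropoxy)cyclohept-2-en-1-one
Conditions: i-BuOH, TsOH·H2O (cat.), toluene, reflux, Dean–Stark
Reagents that add atoms: 2-methylpropan-1-ol, CC(C)CO
Why: Acid-catalysed enol ether formation from the cyclic 1,3-diketone with azeotropic removal of water should give the vinylogous ester, which masks one carbonyl and directs later enolate chemistry to C-7.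

Step 2
Reactants: 2 3-(2-methylpropoxy)cyclohept-2-en-1-one
Product: 4 7,7-dimethyl-3-(2-methylpropoxy)cyclohept-2-en-1-one, via monomethyl vinylogous ester 3 (not isolated)
Conditions: LDA (1.1 equiv), THF, −78 °C, then MeI (1.05 equiv), −78 → 0 °C; recool to −78 °C, LDA (1.2 equiv), then MeI (1.5 equiv), −78 → 0 °C
Reagents that add atoms: iodomethane, CI
Why: Kinetic deprotonation of a 3-alkoxyenone occurs at the alpha' carbon (C-7), so two successive enolate methylations (Stork–Danheiser alkylation) should install the gem-dimethyl group there.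

Step 3
Reactants: 4 7,7-dimethyl-3-(2-methylpropoxy)cyclohept-2-en-1-one
Product: 6 4,4-dimethylcyclohept-2-en-1-one, via allylic alcohol 5 (not isolated)
Conditions: LiAlH4, Et2O, 0 °C; then 1 M aq. HCl, rt
Reagents that add atoms: water, O
Why: 1,2-Reduction of the vinylogous ester carbonyl and acid hydrolysis of the hydroxy enol ether with loss of water should transpose the enone (Stork–Danheiser transposition), placing the gem-dimethyl group gamma to the new carbonyl.

Step 4
Reactants: 6 4,4-dimethylcyclohept-2-en-1-one; 7 but-3-en-1-ylmagnesium bromide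
Product: 10 {[(3R)-3-(but-3-en-1-yl)-4,4-dimethylcyclohept-1-en-1-yl]oxy}trimethylsilane, via dibutenylzinc 8 (not isolated), via zinc enolate 9 (not isolated)
Conditions: 7 (3.2 equiv), ZnCl2 (1.6 equiv), Et2O–THF, 0 °C → rt, then 1,4-dioxane and filtration of MgBrCl; Cu(OTf)2 (2 mol%), (S,R,R)-phosphoramidite ligand from (S)-1,1'-bi-2-naphthol and bis[(R)-1-phenylethyl]amine (4 mol%), 6, toluene, −30 °C; then TMSOTf, −30 → 0 °C; Et3N, pentane work-up
Reagents that add atoms: trimethylsilyl trifluoromethanesulfonate, C[Si](C)(C)OS(=O)(=O)C(F)(F)F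
Why: Copper-catalysed asymmetric conjugate addition of a salt-free dialkylzinc (closely precedented for 4,4-dimethylcyclohex-2-enone and cyclohept-2-enone) should set the butenyl-bearing stereocentre by ligand control of the enone face, and O-silylation of the zinc enolate fixes the enolate double bond toward that stereocentre.

Step 5
Reactants: 10 {[(3R)-3-(but-3-en-1-yl)-4,4-dimethylcyclohept-1-en-1-yl]oxy}trimethylsilane
Product: 13 (3S)-3-(but-3-en-1-yl)-2-diazo-4,4-dimethylcycloheptan-1-one, via lithium enolate 11 (not isolated), via trifluoroacetyl ketone 12 (not isolated)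
Conditions: MeLi (1.05 equiv), THF, 0 °C → rt; −78 °C, CF3CO2CH2CF3; aq. work-up; then 4-acetamidobenzenesulfonyl azide, Et3N, H2O (1 equiv), MeCN, rt
Reagents that add atoms: 4-acetamidobenzenesulfonyl azide, CC(=O)Nc1ccc(cc1)S(=O)(=O)N=[N+]=[N-]
Why: Si–O cleavage by MeLi gives the regiodefined lithium enolate, which is C-trifluoroacetylated and then undergoes deacylative Regitz diazo transfer, so the diazo group should land on the hindered alpha-carbon next to the stereocentre, which kinetic enolisation of the ketone would not reach; the beta-stereocentre is not enolisable.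

Step 6
Reactants: 14 (3R)-5-methoxy-3-methyl-5-oxopentanoic acid
Product: 15 methyl (3R)-5-hydroxy-3-methylpentanoate
Conditions: BH3·SMe2, THF, 0 °C → rt; MeOH quench; crude used at once
Reagents that add atoms: none
Why: Borane reduces a carboxylic acid much faster than an ester (chemoselective acid reduction), which differentiates the two arms of the chiral-pool glutarate without touching the stereocentre.

Step 7
Reactants: 15 methyl (3R)-5-hydroxy-3-methylpentanoate
Product: 16 methyl (3S)-5-iodo-3-methylpentanoate
Conditions: PPh3, I2, imidazole, CH2Cl2, 0 °C → rt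
Reagents that add atoms: iodine, II
Why: Appel-type iodination of the primary alcohol proceeds by SN2 displacement of the oxyphosphonium group and, run immediately, should pre-empt lactonisation of the hydroxy ester (the descriptor changes only through priority rules).

Step 8
Reactants: 16 methyl (3S)-5-iodo-3-methylpentanoate
Product: 17 (3S)-5-iodo-3-methylpentan-1-ol
Conditions: i-Bu2AlH (2.2 equiv), CH2Cl2, −78 → 0 °C; aq. potassium sodium tartrate
Reagents that add atoms: none
Why: Hydride reduction of the ester with i-Bu2AlH at low temperature should give the primary alcohol while leaving the primary alkyl iodide intact.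

Step 9
Reactants: 17 (3S)-5-iodo-3-methylpentan-1-ol
Product: 18 tert-butyl{[(3S)-5-iodo-3-methylpentyl]oxy}dimethylsilane
Conditions: TBSCl, imidazole, CH2Cl2, rt
Reagents that add atoms: tert-butyl(chloro)dimethylsilane, CC(C)(C)[Si](C)(C)Cl
Why: Standard silylation protects the alcohol as a silyl ether that tolerates the organolithium chemistry of step 10 and is later removed under the oxidation conditions of step 12.

Step 10
Reactants: 13 (3S)-3-(but-3-en-1-yl)-2-diazo-4,4-dimethylcycloheptan-1-one; 18 tert-butyl{[(3S)-5-iodo-3-methylpentyl]oxy}dimethylsilane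
Product: 22 (4R)-6-[(tert-butyldimethylsilyl)oxy]-1-[(1R,2S)-2-(but-3-en-1-yl)-1,3,3-trimethylcyclohexyl]-4-methylhexan-1-one, via ketene 19 (not isolated), via alkyllithium 20 (not isolated), via lithium enolate 21 (not isolated)
Conditions: 13, hν (medium-pressure Hg lamp, Pyrex), Et2O, −78 °C until N2 evolution ends; second flask: 18, t-BuLi (2.0 equiv), Et2O–pentane, −78 °C; cannulate 20 (1.05 equiv) into 19, −78 °C; then DMPU, MeI (5 equiv), −78 → −20 °C
Reagents that add atoms: iodomethane, CI
Why: Proposed new method: Photolysis of the cyclic, s-cis-locked 2-diazo ketone should trigger a Wolff rearrangement in which the ring CH2 (C-7) shifts from the carbonyl carbon to the diazo carbon with loss of N2, so that the seven-membered ring contracts to the cyclohexane and the former ring carbonyl is extruded as the exocyclic ketene carbon; the six-membered ring is thus closed by 1,2-shift (ring contraction), not by an end-to-end cyclisation. Alkyllithium 20 then adds to the ketene carbonyl carbon to give the tetrasubstituted lithium enolate 21 regiospecifically (the ketone itself would enolise toward the side-chain CH2 instead), and MeI C-alkylates it to create the quaternary carbon. The closest known reaction types are the photo-Wolff ring contraction of 2-diazocycloalkanones, the addition of organolithiums to isolated ketenes to give defined enolates, and the alkylation of exocyclic enolates of cyclohexyl ketones and esters; their telescoped use on a Wolff ketene is the new element. The new quaternary stereocentre is controlled by the adjacent butenyl-bearing stereocentre: the exocyclic enolate is attacked on the ring face opposite that substituent (the gem-dimethyl group puts one methyl on each face and gives no net bias), which places methyl trans and the acyl group cis to the butenyl chain as the target requires. The step needs the Wolff shift to outrun carbene chemistry (secured by the cyclic s-cis diazo ketone and direct irradiation at low temperature), single addition of RLi (the enolate formed is inert to a second addition), and C- over O-methylation without enolate equilibration (MeI in excess, DMPU, low temperature).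

Step 11
Reactants: 22 (4R)-6-[(tert-butyldimethylsilyl)oxy]-1-[(1R,2S)-2-(but-3-en-1-yl)-1,3,3-trimethylcyclohexyl]-4-methylhexan-1-one
Product: 23 (4R)-6-[(tert-butyldimethylsilyl)oxy]-4-methyl-1-[(1R,2S)-1,3,3-trimethyl-2-(3-oxobutyl)cyclohexyl]hexan-1-one
Conditions: PdCl2 (10 mol%), CuCl (1 equiv), O2 (1 atm), DMF–H2O (7:1), rt
Reagents that add atoms: water, O
Why: Tsuji–Wacker oxidation of the unhindered terminal alkene by PdCl2 (divalent palladium, regenerated by CuCl/O2) should give the methyl ketone with Markovnikov selectivity and unmask the 3-oxobutyl chain; any silyl ether lost here converges in step 12.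

Step 12
Reactants: 23 (4R)-6-[(tert-butyldimethylsilyl)oxy]-4-methyl-1-[(1R,2S)-1,3,3-trimethyl-2-(3-oxobutyl)cyclohexyl]hexan-1-one
Product: 24 (3R)-3-methyl-6-oxo-6-[(1R,2S)-1,3,3-trimethyl-2-(3-oxobutyl)cyclohexyl]hexanoic acid
Conditions: CrO3, H2SO4, H2O, acetone, 0 °C → rt
Reagents that add atoms: water, O
Why: Aqueous chromic acid (hexavalent chromium) cleaves the primary silyl ether and oxidises the freed alcohol through the aldehyde hydrate to the carboxylic acid in one operation (Jones oxidation), and no stereocentre is alpha to a carbonyl that could epimerise.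

Step 13
Reactants: 24 (3R)-3-methyl-6-oxo-6-[(1R,2S)-1,3,3-trimethyl-2-(3-oxobutyl)cyclohexyl]hexanoic acid; 25 [(4S)-2,2-dimethyl-1,3-dioxolan-4-yl]methanol
Product: 26 [(4R)-2,2-dimethyl-1,3-dioxolan-4-yl]methyl (3R)-3-methyl-6-oxo-6-[(1R,2S)-1,3,3-trimethyl-2-(3-oxobutyl)cyclohexyl]hexanoate
Conditions: EDC·HCl, DMAP, CH2Cl2, 0 °C → rt
Reagents that add atoms: none
Why: Steglich esterification of the unhindered acid with the primary alcohol of (S)-solketal should bring in the glycerol stereocentre from the chiral pool without touching it (the descriptor changes only through priority rules).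

Step 14
Reactants: 26 [(4R)-2,2-dimethyl-1,3-dioxolan-4-yl]methyl (3R)-3-methyl-6-oxo-6-[(1R,2S)-1,3,3-trimethyl-2-(3-oxobutyl)cyclohexyl]hexanoate
Product: 27 (2R)-2,3-dihydroxypropyl (3R)-3-methyl-6-oxo-6-[(1R,2S)-1,3,3-trimethyl-2-(3-oxobutyl)cyclohexyl]hexanoate
Conditions: AcOH–H2O (4:1), rt → 40 °C
Reagents that add atoms: none
Why: Mild acid hydrolysis of the isopropylidene ketal frees the 1,2-diol, and the weak acid and low temperature are chosen to keep the acyl group on its primary oxygen so that acyl migration does not scramble the glycerol stereocentre.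

Step 15
Reactants: 27 (2R)-2,3-dihydroxypropyl (3R)-3-methyl-6-oxo-6-[(1R,2S)-1,3,3-trimethyl-2-(3-oxobutyl)cyclohexyl]hexanoate
Product: 28 (2R)-3-(acetyloxy)-2-hydroxypropyl (3R)-3-methyl-6-oxo-6-[(1R,2S)-1,3,3-trimethyl-2-(3-oxobutyl)cyclohexyl]hexanoate
Conditions: AcCl (1.05 equiv), 2,4,6-collidine, CH2Cl2, −78 °C
Reagents that add atoms: acetyl chloride, CC(Cl)=O
Why: Kinetic acylation with AcCl and the hindered base collidine at low temperature should discriminate the primary from the secondary hydroxyl (regioselective esterification) and give the 1,3-diacylglycerol target.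

**Compound list**

1 | cycloheptane-1,3-dione | O=C1CCCCC(=O)C1 | starting material
2 | 3-(2-methylpropoxy)cyclohept-2-en-1-one | CC(C)COC1=CC(=O)CCCC1 | intermediate
3 | 7-methyl-3-(2-methylpropoxy)cyclohept-2-en-1-one (racemic) | CC(C)COC1=CC(=O)C(C)CCC1 | intermediate
4 | 7,7-dimethyl-3-(2-methylpropoxy)cyclohept-2-en-1-one | CC(C)COC1=CC(=O)C(C)(C)CCC1 | intermediate
5 | 7,7-dimethyl-3-(2-methylpropoxy)cyclohept-2-en-1-ol (racemic) | CC(C)COC1=CC(O)C(C)(C)CCC1 | intermediate
6 | 4,4-dimethylcyclohept-2-en-1-one | O=C1C=CC(C)(C)CCC1 | intermediate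
7 | but-3-en-1-ylmagnesium bromide | C=CCC[Mg]Br | starting material
8 | di(but-3-en-1-yl)zinc | C=CCC[Zn]CCC=C | intermediate
9 | (but-3-en-1-yl)zinc (3R)-3-(but-3-en-1-yl)-4,4-dimethylcyclohept-1-en-1-olate | C=CCC[C@H]1C(C)(C)CCCC(O[Zn]CCC=C)=C1 | intermediate
10 | {[(3R)-3-(but-3-en-1-yl)-4,4-dimethylcyclohept-1-en-1-yl]oxy}trimethylsilane | C=CCC[C@H]1C(C)(C)CCCC(O[Si](C)(C)C)=C1 | intermediate
11 | lithium (3R)-3-(but-3-en-1-yl)-4,4-dimethylcyclohept-1-en-1-olate | C=CCC[C@H]1C(C)(C)CCCC([O-])=C1.[Li+] | intermediate
12 | (3R)-3-(but-3-en-1-yl)-4,4-dimethyl-2-(trifluoroacetyl)cycloheptan-1-one (C-2 undefined, largely enol) | C=CCC[C@H]1C(C)(C)CCCC(=O)C1C(=O)C(F)(F)F | intermediate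
13 | (3S)-3-(but-3-en-1-yl)-2-diazo-4,4-dimethylcycloheptan-1-one | C=CCC[C@H]1C(C)(C)CCCC(=O)C1=[N+]=[N-] | intermediate
14 | (3R)-5-methoxy-3-methyl-5-oxopentanoic acid [methyl hydrogen (R)-3-methylglutarate] | OC(=O)C[C@@H](C)CC(=O)OC | starting material
15 | methyl (3R)-5-hydroxy-3-methylpentanoate | OCC[C@@H](C)CC(=O)OC | intermediate
16 | methyl (3S)-5-iodo-3-methylpentanoate | ICC[C@@H](C)CC(=O)OC | intermediate
17 | (3S)-5-iodo-3-methylpentan-1-ol | ICC[C@@H](C)CCO | intermediate
18 | tert-butyl{[(3S)-5-iodo-3-methylpentyl]oxy}dimethylsilane | ICC[C@@H](C)CCO[Si](C)(C)C(C)(C)C | intermediate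
19 | [(2S)-2-(but-3-en-1-yl)-3,3-dimethylcyclohexylidene]methanone (ketene) | C=CCC[C@H]1C(C)(C)CCCC1=C=O | intermediate
20 | {(3R)-5-[(tert-butyldimethylsilyl)oxy]-3-methylpentyl}lithium | [Li]CC[C@@H](C)CCO[Si](C)(C)C(C)(C)C | intermediate
21 | lithium (4R)-6-[(tert-butyldimethylsilyl)oxy]-1-[(2S)-2-(but-3-en-1-yl)-3,3-dimethylcyclohexylidene]-4-methylhexan-1-olate | C=CCC[C@H]1C(C)(C)CCCC1=C([O-])CC[C@@H](C)CCO[Si](C)(C)C(C)(C)C.[Li+] | intermediate
22 | (4R)-6-[(tert-butyldimethylsilyl)oxy]-1-[(1R,2S)-2-(but-3-en-1-yl)-1,3,3-trimethylcyclohexyl]-4-methylhexan-1-one | C=CCC[C@H]1C(C)(C)CCC[C@@]1(C)C(=O)CC[C@@H](C)CCO[Si](C)(C)C(C)(C)C | intermediate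
23 | (4R)-6-[(tert-butyldimethylsilyl)oxy]-4-methyl-1-[(1R,2S)-1,3,3-trimethyl-2-(3-oxobutyl)cyclohexyl]hexan-1-one | CC(=O)CC[C@H]1C(C)(C)CCC[C@@]1(C)C(=O)CC[C@@H](C)CCO[Si](C)(C)C(C)(C)C | intermediate
24 | (3R)-3-methyl-6-oxo-6-[(1R,2S)-1,3,3-trimethyl-2-(3-oxobutyl)cyclohexyl]hexanoic acid | CC(=O)CC[C@H]1C(C)(C)CCC[C@@]1(C)C(=O)CC[C@@H](C)CC(=O)O | intermediate
25 | [(4S)-2,2-dimethyl-1,3-dioxolan-4-yl]methanol [(S)-solketal] | CC1(C)OC[C@H](CO)O1 | starting material
26 | [(4R)-2,2-dimethyl-1,3-dioxolan-4-yl]methyl (3R)-3-methyl-6-oxo-6-[(1R,2S)-1,3,3-trimethyl-2-(3-oxobutyl)cyclohexyl]hexanoate | CC(=O)CC[C@H]1C(C)(C)CCC[C@@]1(C)C(=O)CC[C@@H](C)CC(=O)OC[C@H]2COC(C)(C)O2 | intermediate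
27 | (2R)-2,3-dihydroxypropyl (3R)-3-methyl-6-oxo-6-[(1R,2S)-1,3,3-trimethyl-2-(3-oxobutyl)cyclohexyl]hexanoate | CC(=O)CC[C@H]1C(C)(C)CCC[C@@]1(C)C(=O)CC[C@@H](C)CC(=O)OC[C@H](O)CO | intermediate
28 | (2R)-3-(acetyloxy)-2-hydroxypropyl (3R)-3-methyl-6-oxo-6-[(1R,2S)-1,3,3-trimethyl-2-(3-oxobutyl)cyclohexyl]hexanoate | CC(=O)CC[C@H]1C(C)(C)CCC[C@@]1(C)C(=O)CC[C@@H](C)CC(=O)OC[C@H](O)COC(C)=O | target

**Step count**

Total steps: 15. Longest linear sequence: 11 (steps 1–5 and 10–15); steps 6–9 form the side-chain branch.

**Steps most likely to fail**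

Step 10 (proposed new method). What may go wrong: carbene pathways during photolysis (1,2-hydride shift from the neighbouring CH, cyclopropanation of the butenyl alkene) competing with the Wolff shift; proton transfer between enolate 21 and product 22 leading to over-methylation at the side-chain CH2; O-methylation of the hindered enolate.

The fallback uses known chemistry in separate operations and sets out from 13. Photolysis in MeOH (hν, Pyrex, rt) should give, by Wolff ring contraction and methanol capture, methyl (2R)-2-(but-3-en-1-yl)-3,3-dimethylcyclohexane-1-carboxylate F1 as C-1 epimers. Deprotonation with LDA (THF, −78 °C) and methylation with MeI anti to the butenyl group should give methyl (1R,2S)-2-(but-3-en-1-yl)-1,3,3-trimethylcyclohexane-1-carboxylate F2. LiAlH4 reduction gives [(1R,2S)-2-(but-3-en-1-yl)-1,3,3-trimethylcyclohexyl]methanol F3, and Dess–Martin oxidation gives (1R,2S)-2-(but-3-en-1-yl)-1,3,3-trimethylcyclohexane-1-carbaldehyde F4. Addition of alkyllithium 20 (from 18 and t-BuLi) gives (4R)-6-[(tert-butyldimethylsilyl)oxy]-1-[(1R,2S)-2-(but-3-en-1-yl)-1,3,3-trimethylcyclohexyl]-4-methylhexan-1-ol F5 as carbinol epimers. A second Dess–Martin oxidation comes back to the route at 22.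

Step 4. What may go wrong: slow or poorly face-selective alkyl transfer to an enone whose beta-carbon is flanked by the quaternary centre, or incomplete O-silylation of the zinc enolate.

The fallback sets the same stereocentre by hydride delivery instead of alkyl delivery and sets out from 4. Addition of 7 (CeCl3, THF, −78 °C) to the vinylogous ester carbonyl followed by aqueous acid (Stork–Danheiser transposition) should give 3-(but-3-en-1-yl)-4,4-dimethylcyclohept-2-en-1-one F6. Copper hydride-catalysed asymmetric conjugate reduction (CuCl, NaOt-Bu, the p-Tol-BINAP antipode that gives the 3R product, Me(EtO)2SiH, toluene) should give the regiodefined silyl enol ether {[(3R)-3-(but-3-en-1-yl)-4,4-dimethylcyclohept-1-en-1-yl]oxy}diethoxy(methyl)silane F7. MeLi converts F7 into lithium enolate 11, and the remainder of step 5 comes back to the route at 13.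

Step 5. What may go wrong: O- instead of C-trifluoroacetylation of the hindered enolate, or incomplete deacylative diazo transfer next to the neopentyl-like stereocentre.

The fallback goes through an oxime instead of an acyl activating group and sets out from 10. MeLi gives enolate 11, which is nitrosated at carbon with isoamyl nitrite (THF, −78 → 0 °C) to give (3S)-3-(but-3-en-1-yl)-2-(hydroxyimino)-4,4-dimethylcycloheptan-1-one F8. A Forster reaction (NH2Cl from NaOCl and aqueous NH3, NaOH, 0 °C) converts the oxime into the diazo group and comes back to the route at 13.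

**Further compounds**

F1 | step 10 | methyl (2R)-2-(but-3-en-1-yl)-3,3-dimethylcyclohexane-1-carboxylate (C-1 epimers) | C=CCC[C@H]1C(C)(C)CCCC1C(=O)OC
F2 | step 10 | methyl (1R,2S)-2-(but-3-en-1-yl)-1,3,3-trimethylcyclohexane-1-carboxylate | C=CCC[C@H]1C(C)(C)CCC[C@@]1(C)C(=O)OC
F3 | step 10 | [(1R,2S)-2-(but-3-en-1-yl)-1,3,3-trimethylcyclohexyl]methanol | C=CCC[C@H]1C(C)(C)CCC[C@@]1(C)CO
F4 | step 10 | (1R,2S)-2-(but-3-en-1-yl)-1,3,3-trimethylcyclohexane-1-carbaldehyde | C=CCC[C@H]1C(C)(C)CCC[C@@]1(C)C=O
F5 | step 10 | (4R)-6-[(tert-butyldimethylsilyl)oxy]-1-[(1R,2S)-2-(but-3-en-1-yl)-1,3,3-trimethylcyclohexyl]-4-methylhexan-1-ol (C-1 epimers) | C=CCC[C@H]1C(C)(C)CCC[C@@]1(C)C(O)CC[C@@H](C)CCO[Si](C)(C)C(C)(C)C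
F6 | step 4 | 3-(but-3-en-1-yl)-4,4-dimethylcyclohept-2-en-1-one | C=CCCC1=CC(=O)CCCC1(C)C
F7 | step 4 | {[(3R)-3-(but-3-en-1-yl)-4,4-dimethylcyclohept-1-en-1-yl]oxy}diethoxy(methyl)silane | C=CCC[C@H]1C(C)(C)CCCC(O[Si](C)(OCC)OCC)=C1
F8 | step 5 | (3S)-3-(but-3-en-1-yl)-2-(hydroxyimino)-4,4-dimethylcycloheptan-1-one | C=CCC[C@H]1C(C)(C)CCCC(=O)C1=NO
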